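- Over the 40 min of each run, L makes X, and X then leaves by two roads: two X pair to X2, or one X is captured by Q to give Q.X.

| setting | red | amber | grey |
|---|---|---|---|
| L | 0.10 M | 0.10 M (fed, over 25 min) | 0.10 M |
| Q | 0.200 M | 0.200 M | 0.200 M (fed, over 25 min) |
| time | 40 min | 40 min | 40 min |
| remark | everything together at the start | all else is in the flask from the start; the feed brings no volume worth counting | all else is in the flask from the start; the feed brings no volume worth counting |

- which flask leads in amount of X2, in percent of the L charged ("all alike" within 1.5 percentage points) (red / amber / grey / all alike)
- how much X2 is there at the end, in percent of the L charged: red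
- how much X2 is there at the end, in percent of the L charged: amber
- how much X2 is there at the end, in percent of the L charged: grey

- in percentages every species weighs as the L in it: one X2 counts as two
- two of one species on the left: rate k times its square, two consumed each time
- run time (red): 40 min

    L → X (k1 = 0.033 min⁻¹)
    Q + X → Q.X (k2 = 0.076 L mol⁻¹ min⁻¹)
    2 X → X2 (k3 = 0.30 L mol⁻¹ min⁻¹)
    L ⇌ Z (K4 = 15, k4 = 0.030 min⁻¹)

- Pairing goes with the square of X, while capture goes with its first power and is pseudo-first-order as long as Q stands near its charge, so with Q held there the road that leads changes with the concentration of X.
- We call the level at which both roads remove X equally, with Q at its charge, the crossover concentration, 0.0253 M; pairing's share of the loss is then X over X plus crossover.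
- In red, L leaves at 0.0630 min⁻¹ if we drop the return from Z, whose constant is 0.00200 min⁻¹, so about 0.0524 M can become X, and we reckon 0.0482 M made by the end.
- From above: if X were lost by capture alone, with Q at its charge, pairing along the resulting curve of X would give 18.8%.
- From below: if X were lost first-order at 0.0441 min⁻¹, the constant with Q at its charge and X at the amount made by the end, pairing would give 8.66%.
- Tightening: what is made in red is twice the crossover, so we commit to X ending at crossover and the rest splitting evenly, which gives 11.4%.
- For amber we reckon 0.0421 M made by the end, and the same rule gives 8.40%.
- In grey, we take mean Q during the feed as half its charge, so the crossover halves and, with X taken at the full crossover, pairing's share is 0.667 until 0.0415 M is made; we reckon 14.1%, and our leader is grey.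
- The forecast names grey, with red 13%, amber 7.6% and grey 14.3%, citing “having little Q there at first to scavenge X”; its red figure lies inside our bracket, above our own.
- The simulation gives grey: red 12.9%, inside the bracket, amber 7.46%, grey 14.5%. At 20.0 min, grey held Q at 78.5% of its charge and Q.X at 2.96%, red 97.2% and 5.64%. Going down from the charge, 0.0553 M is the nearest amount of L at which grey's answer has moved by 5 points. A grey flask charged with 0.025 M of L lies below that: its X ended at 0.00776 M, less than the crossover 0.0253 M, so pairing's share at that end reads 23.5%, and that flask holds X2 at 4.89% beside Q.X at 12.9%.

Its constants stand for no real mixture.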